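## Retrosynthetic overview

1. Tuberatolide B (18) comes from desilylation of 17. Compound 17 comes from one double ring-closing metathesis of ester 15, which has no ring other than the arene. The 2H-pyran ring of the chromene closes first (C3=C4), and the furan-2(5H)-one closes second (Cα=Cβ, which is C3=C4 of the lactone).
2. Enabling feature: in each O-heterocycle the only endocyclic C=C starts at the O-bearing stereocentre (chromene O1–C2–C3=C4–C4a; butenolide O–Cγ–Cβ=Cα–C=O). Each ring therefore opens to a vinyl-bearing allylic C–O stereocentre plus a second terminal alkene, held in reach by the aryl ether or the ester. The two remaining alkenes are trisubstituted.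
3. Ester 15 comes from Rh-catalysed asymmetric addition of acid 13 (sulcatone + CO) to the terminal alkyne 10. This joins the fragments and sets Cγ as R.
4. Alkyne 10 comes from bromination and propargylation of 8. Compound 8 comes from Pd-catalysed asymmetric O-allylation of vinylphenol 4 (from methylhydroquinone) with 8-hydroxygeranyl carbonate 7. This sets C2 as S, and the E alkene is inherited from geraniol.

Key step: step 12

Assumption: the ligand antipode named in step 11 is taken to give the configuration drawn. Both antipodes of each ligand (steps 6 and 11) are accessible, so a reversed sense of induction in step 11 would be met by exchanging the antipode.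

## Route

Step 1
Reactants: 1 2-methylhydroquinone
Product: 2 4-(tert-butyldimethylsilyloxy)-2-methylphenol
Conditions: TBSCl (1.0 equiv), imidazole, CH2Cl2/DMF, 0 °C
Reagents that add atoms: tert-butyldimethylsilyl chloride, CC(C)(C)[Si](C)(C)Cl
Why: Selective O-silylation, in which the hydroxyl group without an ortho substituent should react faster than the one next to the methyl group.

Step 2
Reactants: 2 4-(tert-butyldimethylsilyloxy)-2-methylphenol
Product: 3 5-(tert-butyldimethylsilyloxy)-2-hydroxy-3-methylbenzaldehyde
Conditions: MgCl2, Et3N, (CH2O)n, MeCN, reflux; aq. HCl work-up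
Reagents that add atoms: paraformaldehyde (as formaldehyde), C=O
Why: Casnati–Skattebøl ortho-formylation, in which the magnesium phenoxide delivers formaldehyde to the only free ortho position and a second formaldehyde takes up the hydride.

Step 3
Reactants: 3 5-(tert-butyldimethylsilyloxy)-2-hydroxy-3-methylbenzaldehyde
Product: 4 4-(tert-butyldimethylsilyloxy)-2-ethenyl-6-methylphenol
Conditions: MePPh3Br, KHMDS (both in excess over the phenol), THF, 0 °C to rt
Reagents that add atoms: methyltriphenylphosphonium bromide, C[P+](c1ccccc1)(c1ccccc1)c1ccccc1.[Br-]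
Why: Wittig methylenation, in which excess ylide covers the acidic phenol and the aryl silyl ether should tolerate the non-nucleophilic amide base.

Step 4
Reactants: 5 geraniol
Product: 6 geranyl methyl carbonate
Conditions: ClCO2Me, pyridine, CH2Cl2, 0 °C
Reagents that add atoms: methyl chloroformate, COC(=O)Cl
Why: O-acylation of a primary allylic alcohol with a chloroformate, which leaves the E alkene untouched.

Step 5
Reactants: 6 geranyl methyl carbonate
Product: 7 (2E,6E)-8-hydroxy-3,7-dimethylocta-2,6-dien-1-yl methyl carbonate
Conditions: SeO2 (cat.), t-BuOOH, salicylic acid (cat.), CH2Cl2, 0 °C to rt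
Reagents that add atoms: tert-butyl hydroperoxide, CC(C)(C)OO
Why: Riley allylic oxidation (ene reaction followed by [2,3]-sigmatropic shift), which should attack the electron-richer distal alkene and oxidise its E methyl group, as is known for geranyl esters.

Step 6
Reactants: 4 4-(tert-butyldimethylsilyloxy)-2-ethenyl-6-methylphenol; 7 (2E,6E)-8-hydroxy-3,7-dimethylocta-2,6-dien-1-yl methyl carbonate
Product: 8 (2E,6S)-6-[4-(tert-butyldimethylsilyloxy)-2-ethenyl-6-methylphenoxy]-2,6-dimethylocta-2,7-dien-1-ol
Conditions: Pd2(dba)3·CHCl3 (cat.), DACH-phenyl Trost ligand (cat., enantiomer as required for (6S)-8), CH2Cl2, 0 °C to rt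
Reagents that add atoms: none
Why: Pd-catalysed asymmetric allylic O-alkylation (Tsuji–Trost type), in which the phenoxide freed by the departing methoxide attacks the more substituted terminus of the π-allyl complex under kinetic control and the ligand pocket selects the allyl face, setting the quaternary C–O stereocentre as S.

Step 7
Reactants: 8 (2E,6S)-6-aryloxy-2,6-dimethylocta-2,7-dien-1-ol
Product: 9 (3S,6E)-8-bromo-3,7-dimethylocta-1,6-dien-3-yl 4-(tert-butyldimethylsilyloxy)-2-ethenyl-6-methylphenyl ether
Conditions: CBr4, PPh3, CH2Cl2, −20 °C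
Reagents that add atoms: carbon tetrabromide, BrC(Br)(Br)Br
Why: Appel bromination under neutral conditions, which should spare the acid-sensitive tertiary allylic aryl ether and keep the E geometry.

Step 8
Reactants: 9 (3S,6E)-8-bromo-3,7-dimethylocta-1,6-dien-3-yl aryl ether
Product: 10 (3S,6E)-3,7-dimethylundeca-1,6-dien-10-yn-3-yl 4-(tert-butyldimethylsilyloxy)-2-ethenyl-6-methylphenyl ether
Conditions: propargyl bromide, Mg, ZnBr2 (cat.), Et2O (gives allenylmagnesium bromide); then 9, Et2O, 0 °C to rt, no copper salt
Reagents that add atoms: propargyl bromide, C#CCBr (used as allenylmagnesium bromide, C=C=C[Mg]Br)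
Why: SE2' coupling of an allenyl Grignard reagent with a primary allylic bromide to give a 1,5-enyne, in which any allenyl isomer formed is allene 14, through which step 11 runs anyway, and the absence of copper protects the allylic aryl ether from displacement.

Step 9
Reactants: 11 6-methylhept-5-en-2-one (sulcatone)
Product: 12 6-methylhepta-1,5-dien-2-yl trifluoromethanesulfonate
Conditions: LDA, THF, −78 °C; PhNTf2, −78 to 0 °C
Reagents that add atoms: N-phenylbis(trifluoromethanesulfonimide), O=S(=O)(N(c1ccccc1)S(=O)(=O)C(F)(F)F)C(F)(F)F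
Why: Kinetic enolate formation on the methyl side of a methyl ketone, followed by O-triflation.

Step 10
Reactants: 12 6-methylhepta-1,5-dien-2-yl trifluoromethanesulfonate
Product: 13 6-methyl-2-methylidenehept-5-enoic acid
Conditions: Pd(OAc)2 (cat.), dppf (cat.), CO (1 atm), H2O, Et3N, DMF, 50 °C; then dil. HCl
Reagents that add atoms: carbon monoxide, [C-]#[O+]; water, O
Why: Pd-catalysed hydroxycarbonylation of an alkenyl triflate (oxidative addition, CO insertion, hydrolysis of the acyl-Pd species), which gives the 2-substituted acrylic acid directly.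

Step 11
Reactants: 10 (3S,6E)-3,7-dimethylundeca-1,6-dien-10-yn-3-yl aryl ether; 13 6-methyl-2-methylidenehept-5-enoic acid
Product: 15 (3R,5E,9S)-9-[4-(tert-butyldimethylsilyloxy)-2-ethenyl-6-methylphenoxy]-5,9-dimethylundeca-1,5,10-trien-3-yl 6-methyl-2-methylidenehept-5-enoate, via (3S,6E)-3,7-dimethylundeca-1,6,9,10-tetraen-3-yl aryl ether (terminal allene) 14 (not isolated)
Conditions: [Rh(cod)Cl]2 (cat.), (S,S)-Cp-DIOP (cyclopentylidene analogue of DIOP, cat.), 13 (1.3 equiv), ClCH2CH2Cl, 60–70 °C
Reagents that add atoms: none
Why: Rh-catalysed redox-neutral coupling of a terminal alkyne with a carboxylic acid to a branched allylic ester (Rh–H isomerises the alkyne to allene 14, hydrometalation gives a π-allyl-Rh carboxylate, and C–O bond formation occurs at the substituted terminus), with the chiral diphosphine alone setting the new carbinol centre as R because the existing stereocentre is remote.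

Step 12
Reactants: 15 (3R,5E,9S)-9-aryloxy-5,9-dimethylundeca-1,5,10-trien-3-yl 6-methyl-2-methylidenehept-5-enoate
Product: 17 (5R)-5-{(2E)-5-[(2S)-6-(tert-butyldimethylsilyloxy)-2,8-dimethyl-2H-chromen-2-yl]-2-methylpent-2-en-1-yl}-3-(4-methylpent-3-en-1-yl)furan-2(5H)-one, via (3R,5E)-8-[(2S)-6-(tert-butyldimethylsilyloxy)-2,8-dimethyl-2H-chromen-2-yl]-5-methylocta-1,5-dien-3-yl 6-methyl-2-methylidenehept-5-enoate 16 (not isolated)
Conditions: Hoveyda–Grubbs II (10 mol % in two portions), 1,4-benzoquinone (cat.), toluene (2 mM), Ar sparge, 40 °C, then 80 °C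
Reagents that add atoms: none
Why: Double ring-closing olefin metathesis by the Chauvin [2+2]/cycloreversion cycle, in which Ru should load first on the most accessible terminal alkene (the styrene) and close onto the vinyl group at C2 to form chromene C3=C4 (16), after which the alkylidene formed at the vinyl group of the allylic ester closes onto the 1,1-disubstituted acrylate carbon to form Cα=Cβ of the butenolide. The closest known reaction types are RCM of o-vinylaryl allyl ethers to 2H-chromenes, RCM of α-alkylacrylates of 1-alken-3-ols to α-alkylbutenolides with NHC–Ru catalysts, and double RCM of tetraenes. The closures are six-membered through the aryl ether tether (O1–C2–C3=C4–C4a–C8a) and five-membered through the ester tether (O–C(=O)–Cα=Cβ–Cγ), each with loss of ethylene and each giving the ring-enforced cis alkene. No stereocentre is created, and since C2 and Cγ only carry the reacting vinyl groups and none of their own bonds is broken, both configurations should pass through unchanged. The step needs pairing selectivity among four terminal and two trisubstituted alkenes, which ring size secures because all other pairings would give 4-, 8-, 9-membered or larger rings, while the one dangerous alternative (a cyclopentene from the C2 vinyl group and the chain C=C) requires Ru to load next to a quaternary carbon and should be outrun by the styrene. High dilution disfavours cross products, and any that form remain metathesis-active and are recycled, whereas the two ring alkenes are inert sinks, and the temperature ramp closes the chromene before the tertiary allylic aryl ether is heated.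

Step 13
Reactants: 17 O-TBS tuberatolide B
Product: 18 tuberatolide B
Conditions: TBAF, AcOH (1:1), THF, 0 °C
Reagents that add atoms: none
Why: Fluoride desilylation of an aryl silyl ether, buffered with acetic acid so that the base-labile γ-hydrogen of the butenolide is not removed and Cγ is not epimerised.

## Compound list

1 | 2-methylhydroquinone | Cc1cc(O)ccc1O | starting material
2 | 4-(tert-butyldimethylsilyloxy)-2-methylphenol | Cc1cc(O[Si](C)(C)C(C)(C)C)ccc1O | intermediate
3 | 5-(tert-butyldimethylsilyloxy)-2-hydroxy-3-methylbenzaldehyde | Cc1cc(O[Si](C)(C)C(C)(C)C)cc(C=O)c1O | intermediate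
4 | 4-(tert-butyldimethylsilyloxy)-2-ethenyl-6-methylphenol | Cc1cc(O[Si](C)(C)C(C)(C)C)cc(C=C)c1O | intermediate
5 | geraniol | CC(C)=CCC/C(C)=C/CO | starting material
6 | geranyl methyl carbonate | CC(C)=CCC/C(C)=C/COC(=O)OC | intermediate
7 | (2E,6E)-8-hydroxy-3,7-dimethylocta-2,6-dien-1-yl methyl carbonate | OC/C(C)=C/CC/C(C)=C/COC(=O)OC | intermediate
8 | (2E,6S)-6-[4-(tert-butyldimethylsilyloxy)-2-ethenyl-6-methylphenoxy]-2,6-dimethylocta-2,7-dien-1-ol | OC/C(C)=C/CC[C@@](C)(C=C)Oc1c(C)cc(O[Si](C)(C)C(C)(C)C)cc1C=C | intermediate
9 | (3S,6E)-8-bromo-3,7-dimethylocta-1,6-dien-3-yl 4-(tert-butyldimethylsilyloxy)-2-ethenyl-6-methylphenyl ether | BrC/C(C)=C/CC[C@@](C)(C=C)Oc1c(C)cc(O[Si](C)(C)C(C)(C)C)cc1C=C | intermediate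
10 | (3S,6E)-3,7-dimethylundeca-1,6-dien-10-yn-3-yl 4-(tert-butyldimethylsilyloxy)-2-ethenyl-6-methylphenyl ether | C#CCC/C(C)=C/CC[C@@](C)(C=C)Oc1c(C)cc(O[Si](C)(C)C(C)(C)C)cc1C=C | intermediate
11 | 6-methylhept-5-en-2-one (sulcatone) | CC(C)=CCCC(C)=O | starting material
12 | 6-methylhepta-1,5-dien-2-yl trifluoromethanesulfonate | CC(C)=CCCC(=C)OS(=O)(=O)C(F)(F)F | intermediate
13 | 6-methyl-2-methylidenehept-5-enoic acid | CC(C)=CCCC(=C)C(=O)O | intermediate
14 | (3S,6E)-3,7-dimethylundeca-1,6,9,10-tetraen-3-yl 4-(tert-butyldimethylsilyloxy)-2-ethenyl-6-methylphenyl ether (allene, not isolated) | C=C=CC/C(C)=C/CC[C@@](C)(C=C)Oc1c(C)cc(O[Si](C)(C)C(C)(C)C)cc1C=C | intermediate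
15 | (3R,5E,9S)-9-[4-(tert-butyldimethylsilyloxy)-2-ethenyl-6-methylphenoxy]-5,9-dimethylundeca-1,5,10-trien-3-yl 6-methyl-2-methylidenehept-5-enoate | C=C[C@@H](C/C(C)=C/CC[C@@](C)(C=C)Oc1c(C)cc(O[Si](C)(C)C(C)(C)C)cc1C=C)OC(=O)C(=C)CCC=C(C)C | intermediate
16 | (3R,5E)-8-[(2S)-6-(tert-butyldimethylsilyloxy)-2,8-dimethyl-2H-chromen-2-yl]-5-methylocta-1,5-dien-3-yl 6-methyl-2-methylidenehept-5-enoate (not isolated) | C=C[C@@H](C/C(C)=C/CC[C@@]1(C)C=Cc2cc(O[Si](C)(C)C(C)(C)C)cc(C)c2O1)OC(=O)C(=C)CCC=C(C)C | intermediate
17 | O-TBS tuberatolide B | CC(C)=CCCC1=C[C@@H](C/C(C)=C/CC[C@@]2(C)C=Cc3cc(O[Si](C)(C)C(C)(C)C)cc(C)c3O2)OC1=O | intermediate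
18 | tuberatolide B | CC(C)=CCCC1=C[C@@H](C/C(C)=C/CC[C@@]2(C)C=Cc3cc(O)cc(C)c3O2)OC1=O | target

## Step count and risks

Total step count: 13.
Longest linear sequence: 9 steps (1, 2, 3, 6, 7, 8, 11, 12, 13).

Steps most likely to fail:

**Step 12.**
- What may go wrong: mis-pairing of the alkenes under the forcing conditions that the acrylate closure needs. This could take the form of metathesis of the C2 vinyl group with the neighbouring trisubstituted chain alkene, which would cleave the chain. It could also take the form of intermolecular cross metathesis before the slow five-membered closure.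
- Fallback (from 8, back at 16): the two closures are separated so that each gets its own catalyst. Compound 8 is closed with the first-generation Grubbs catalyst (CH2Cl2, rt), which engages trisubstituted alkenes of hindered ethers only sluggishly. This gives (2E)-5-[(2S)-6-(tert-butyldimethylsilyloxy)-2,8-dimethyl-2H-chromen-2-yl]-2-methylpent-2-en-1-ol F7. Appel bromination gives the chromene allylic bromide F8. Allenylmagnesium bromide gives the chromene enyne F9. The Rh-catalysed addition of 13 then gives 16, now isolated, which needs only the single α-alkylacrylate RCM to reach 17.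

**Step 6.**
- What may go wrong: slow capture of the trisubstituted π-allyl complex by a phenoxide flanked on both sides. β-Hydride elimination, attack at the primary terminus, re-ionisation of the product or poor facial selectivity could then take over.
- Fallback (from 4, back at 8): resolution replaces asymmetric catalysis. Racemic linalool is converted (n-BuLi, ClCO2Me) into (±)-linalyl methyl carbonate F1. F1 O-allylates 4 under Pd(PPh3)4 in THF at 0 °C, using a small achiral ligand in a tertiary allyl ether formation of the reverse-prenylation type, to give the racemic linalyl aryl ether F2. Preparative chiral-phase SFC gives the (S)-linalyl aryl ether F3. SeO2/t-BuOOH oxidation of its E methyl group then gives 8.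

**Step 11.**
- What may go wrong: β-hydride elimination from the allyl-Rh intermediate towards the activated CH2 next to the trisubstituted alkene. Other possibilities are hydrometalation of the acrylic acid, or insufficient facial selectivity with an α-branched unsaturated acid.
- Fallback (from 9, back at 15): a hydride-free Pd(II) SN2' esterification. Bromide 9 is coupled with the bis(bromomagnesium) salt of propargyl alcohol (EtMgBr, cat. CuCl, THF) to give (5E,9S)-9-aryloxy-5,9-dimethylundeca-5,10-dien-2-yn-1-ol F4. Zn(Cu/Ag) in MeOH/H2O reduces the alkyne to the (2Z,5E)-trienol F5. Cl3CCN/DBU gives the trichloroacetimidate F6. The antipode of the [COP-OAc]2 palladacycle that delivers the R ester then catalyses SN2' substitution by acid 13 (CH2Cl2, rt) to give 15.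

## Further compounds

F1 | step 6 | (±)-linalyl methyl carbonate | CC(C)=CCCC(C)(C=C)OC(=O)OC
F2 | step 6 | racemic linalyl 4-(tert-butyldimethylsilyloxy)-2-ethenyl-6-methylphenyl ether | CC(C)=CCCC(C)(C=C)Oc1c(C)cc(O[Si](C)(C)C(C)(C)C)cc1C=C
F3 | step 6 | (S)-linalyl 4-(tert-butyldimethylsilyloxy)-2-ethenyl-6-methylphenyl ether | CC(C)=CCC[C@@](C)(C=C)Oc1c(C)cc(O[Si](C)(C)C(C)(C)C)cc1C=C
F4 | step 11 | (5E,9S)-9-[4-(tert-butyldimethylsilyloxy)-2-ethenyl-6-methylphenoxy]-5,9-dimethylundeca-5,10-dien-2-yn-1-ol | OCC#CC/C(C)=C/CC[C@@](C)(C=C)Oc1c(C)cc(O[Si](C)(C)C(C)(C)C)cc1C=C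
F5 | step 11 | (2Z,5E,9S)-9-[4-(tert-butyldimethylsilyloxy)-2-ethenyl-6-methylphenoxy]-5,9-dimethylundeca-2,5,10-trien-1-ol | OC/C=C\C/C(C)=C/CC[C@@](C)(C=C)Oc1c(C)cc(O[Si](C)(C)C(C)(C)C)cc1C=C
F6 | step 11 | trichloroacetimidate of F5 | ClC(Cl)(Cl)C(=N)OC/C=C\C/C(C)=C/CC[C@@](C)(C=C)Oc1c(C)cc(O[Si](C)(C)C(C)(C)C)cc1C=C
F7 | step 12 | (2E)-5-[(2S)-6-(tert-butyldimethylsilyloxy)-2,8-dimethyl-2H-chromen-2-yl]-2-methylpent-2-en-1-ol | OC/C(C)=C/CC[C@@]1(C)C=Cc2cc(O[Si](C)(C)C(C)(C)C)cc(C)c2O1
F8 | step 12 | (2S)-2-[(3E)-5-bromo-4-methylpent-3-en-1-yl]-6-(tert-butyldimethylsilyloxy)-2,8-dimethyl-2H-chromene | BrC/C(C)=C/CC[C@@]1(C)C=Cc2cc(O[Si](C)(C)C(C)(C)C)cc(C)c2O1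
F9 | step 12 | (2S)-6-(tert-butyldimethylsilyloxy)-2,8-dimethyl-2-[(3E)-4-methyloct-3-en-7-yn-1-yl]-2H-chromene | C#CCC/C(C)=C/CC[C@@]1(C)C=Cc2cc(O[Si](C)(C)C(C)(C)C)cc(C)c2O1
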